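**Retrosynthetic overview**
1. Feature: in the target the ketone carbon C4 sits on ring A (the hydroquinone ring) ortho to a free phenol and 1,4 to the carboxyl carbon C1, with the methylene C3 and the stereocentre C2 between them.
2. Key disconnection C3–C4 (together with C2–H): a salicylaldehyde C–H bond added across a 2-methylene ester; the aldehyde is gentisaldehyde 1, protected at its non-chelated 5-OH as silyl ether 2.
3. The 2-methylene ester is cut at C1–C2: (E)-geranylacetone 3 already holds C2–C11 with both trisubstituted alkenes; its kinetic enolate 4 gives enol triflate 5, and methoxycarbonylation gives acrylate 6.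
4. Forward: rhodium-catalysed enantioselective hydroacylation of 6 with 2 gives 7 (C2 set as S); hydroxide then removes the aryl silyl ether (8, in the flask) and the methyl ester to give 9.
5. No ring is formed: ring A is bought with 1, and the route makes one skeletal C–C bond and one stereocentre in the key step.

Key step: step 4

Assumptions: 3 is bought as the geometrically pure 5E isomer, and the antipode of QuinoxP* (2,3-bis(tert-butylmethylphosphino)quinoxaline) used in step 4 is whichever one delivers 2S.

**Step 1**
Reactants: 1 2,5-dihydroxybenzaldehyde
Product: 2 5-[(tert-butyldimethylsilyl)oxy]-2-hydroxybenzaldehyde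
Conditions: TBSCl (1.05 equiv), imidazole (2.2 equiv), CH2Cl2, 0 °C → rt
Reagents that add atoms: tert-butyldimethylsilyl chloride, CC(C)(C)[Si](C)(C)Cl
Why: Selective silyl ether formation, because the 2-OH is locked in a hydrogen bond to the formyl oxygen and shielded by the formyl group, so the chlorosilane should react at the free, more nucleophilic 5-OH.

**Step 2**
Reactants: 3 (5E)-6,10-dimethylundeca-5,9-dien-2-one
Product: 5 (5E)-6,10-dimethylundeca-1,5,9-trien-2-yl trifluoromethanesulfonate, via potassium enolate 4 (not isolated)
Conditions: KN(SiMe3)2 (1.1 equiv), THF, −78 °C, slow addition of 3; then PhNTf2 (1.1 equiv), −78 → 0 °C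
Reagents that add atoms: N-phenylbis(trifluoromethanesulfonimide), O=S(=O)(N(c1ccccc1)S(=O)(=O)C(F)(F)F)C(F)(F)F
Why: Kinetic enolisation followed by O-triflation (enol triflate formation), in which the hindered amide base removes a proton from the unhindered methyl group at −78 °C and enolate 4 is trapped on oxygen, while the trisubstituted alkenes and the 5E geometry are untouched.

**Step 3**
Reactants: 5 (5E)-6,10-dimethylundeca-1,5,9-trien-2-yl trifluoromethanesulfonate
Product: 6 methyl (5E)-6,10-dimethyl-2-methylideneundeca-5,9-dienoate
Conditions: Pd(OAc)2 (5 mol %), PPh3 (10 mol %), CO (1 atm), MeOH, Et3N, DMF, rt → 50 °C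
Reagents that add atoms: carbon monoxide, [C-]#[O+]; methanol, CO
Why: Palladium-catalysed alkoxycarbonylation of an alkenyl triflate, in which zerovalent palladium formed in situ adds oxidatively to the C–OTf bond, CO inserts and methanol cleaves the acyl complex of divalent palladium, while the unactivated chain alkenes do not react.

**Step 4**
Reactants: 2 5-[(tert-butyldimethylsilyl)oxy]-2-hydroxybenzaldehyde; 6 methyl (5E)-6,10-dimethyl-2-methylideneundeca-5,9-dienoate (1.5 equiv)
Product: 7 methyl (2S,5E)-2-{2-[5-(tert-butyldimethylsilyloxy)-2-hydroxyphenyl]-2-oxoethyl}-6,10-dimethylundeca-5,9-dienoate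
Conditions: [Rh(cod)2]BF4 (5 mol %), QuinoxP* (5 mol %, antipode chosen for 2S), catalyst pre-hydrogenated then kept under argon, K3PO4 (10 mol %), ClCH2CH2Cl, 40 °C
Reagents that add atoms: none
Why: Proposed new method: rhodium is anchored on the phenoxide oxygen of 2 (phosphate takes the proton) and, as monovalent rhodium, inserts into the adjacent formyl C–H bond to give a five-membered O,C-chelated acyl hydride of trivalent rhodium that is held too rigidly to extrude CO readily; the 1,1-disubstituted alkene of 6 then binds, the hydride migrates to C2 so that the metal ends on the terminal carbon C3 with the ester carbonyl filling the vacated site as a five-membered chelate, and acyl–alkyl reductive elimination makes the C3–C4 bond and returns monovalent rhodium. The closest known reactions are the rhodium-catalysed phenoxide-directed hydroacylation of alkenes with salicylaldehydes and the enantioselective hydroacylation of 2-substituted acrylamides under [Rh(cod)2]BF4 and QuinoxP*, which gives 1,4-keto amides with an α-stereocentre; the untested element is the pairing of a salicylaldehyde with a 2-alkyl acrylate ester, whose carbonyl is a weaker donor than that of an amide. No ring is closed. The only new stereocentre, C2, is created when the hydride is delivered to one enantiotopic face of the coordinated alkene (or, should insertion be reversible, in the reductive elimination that selects between the diastereomeric alkyls), and the P-stereogenic bisphosphine is the sole controlling element, its enantiomer being picked so that 2S results. The step needs linear regiochemistry, secured by the 1,1-disubstitution (the branched alkyl would have to form a quaternary acyl-bearing carbon) and by the ester chelate, and chemoselectivity for the acrylate over the C5=C6 and C9=C10 alkenes, secured because these are trisubstituted, unactivated and carry no donor group to hold them on the metal.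

**Step 5**
Reactants: 7 methyl (2S,5E)-2-{2-[5-(tert-butyldimethylsilyloxy)-2-hydroxyphenyl]-2-oxoethyl}-6,10-dimethylundeca-5,9-dienoate
Product: 9 (2S,5E)-2-[2-(2,5-dihydroxyphenyl)-2-oxoethyl]-6,10-dimethylundeca-5,9-dienoic acid, via hydroquinone methyl ester 8 (not isolated)
Conditions: LiOH·H2O (6 equiv), THF/H2O 3:1 (degassed), argon, 0 °C → rt; then 1 M HCl to pH 3, 0 °C
Reagents that add atoms: lithium hydroxide, [Li+].[OH-]
Why: Base hydrolysis, in which hydroxide attacks silicon of the aryl silyl ether to release the phenoxide of 8 and then saponifies the methyl ester by acyl–oxygen cleavage; the carboxylate resists deprotonation at C2, so the 2S configuration should be kept, and exclusion of oxygen protects the hydroquinone.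

**Compound list**
1 | 2,5-dihydroxybenzaldehyde (gentisaldehyde) | O=Cc1cc(O)ccc1O | starting material
2 | 5-[(tert-butyldimethylsilyl)oxy]-2-hydroxybenzaldehyde | O=Cc1cc(O[Si](C)(C)C(C)(C)C)ccc1O | intermediate
3 | (5E)-6,10-dimethylundeca-5,9-dien-2-one ((E)-geranylacetone) | CC(C)=CCC/C(C)=C/CCC(C)=O | starting material
4 | potassium (5E)-6,10-dimethylundeca-1,5,9-trien-2-olate | CC(C)=CCC/C(C)=C/CCC(=C)[O-].[K+] | intermediate
5 | (5E)-6,10-dimethylundeca-1,5,9-trien-2-yl trifluoromethanesulfonate | CC(C)=CCC/C(C)=C/CCC(=C)OS(=O)(=O)C(F)(F)F | intermediate
6 | methyl (5E)-6,10-dimethyl-2-methylideneundeca-5,9-dienoate | CC(C)=CCC/C(C)=C/CCC(=C)C(=O)OC | intermediate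
7 | methyl (2S,5E)-2-{2-[5-(tert-butyldimethylsilyloxy)-2-hydroxyphenyl]-2-oxoethyl}-6,10-dimethylundeca-5,9-dienoate | CC(C)=CCC/C(C)=C/CC[C@@H](CC(=O)c1cc(O[Si](C)(C)C(C)(C)C)ccc1O)C(=O)OC | intermediate
8 | methyl (2S,5E)-2-[2-(2,5-dihydroxyphenyl)-2-oxoethyl]-6,10-dimethylundeca-5,9-dienoate | CC(C)=CCC/C(C)=C/CC[C@@H](CC(=O)c1cc(O)ccc1O)C(=O)OC | intermediate
9 | (2S,5E)-2-[2-(2,5-dihydroxyphenyl)-2-oxoethyl]-6,10-dimethylundeca-5,9-dienoic acid | CC(C)=CCC/C(C)=C/CC[C@@H](CC(=O)c1cc(O)ccc1O)C(=O)O | target

**Step count**
Total steps: 5. Longest linear sequence: 4 steps (3 → 5 → 6 → 7 → 9; steps 2, 3, 4, 5).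

**Steps most likely to fail**

Step 4 (Proposed new method).
- What may go wrong: the acyl hydride may lose CO or fail to capture the weakly binding acrylate ester. The acrylate may be isomerised into conjugation by reversible hydride insertion. Face discrimination in the hydride transfer may be low.
- Fallback (known chemistry, same C3–C4 bond): an enantioselective intermolecular Stetter reaction catalysed by a chiral N-heterocyclic carbene. This reaction type is established for aryl aldehydes with 2-substituted acrylates; C2 is set by enantioselective protonation of the ester enolate formed after conjugate addition of the Breslow intermediate.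
- It sets out from 1 and 6. A free ortho phenol would quench carbene and base, so 1 is converted with NaH and MOMCl in DMF into 2,5-bis(methoxymethoxy)benzaldehyde F1.
- F1 and 6, with a chiral bicyclic N-aryl triazolium salt (10 mol %) and KOtBu (10 mol %) in toluene at rt, should give methyl (2S,5E)-2-{2-[2,5-bis(methoxymethoxy)phenyl]-2-oxoethyl}-6,10-dimethylundeca-5,9-dienoate F2, the catalyst antipode being chosen for 2S.
- Both acetals are then removed with 3 M HCl in MeOH at rt, which the trisubstituted alkenes should tolerate. This gives 8, where the fallback rejoins the route; 8 is hydrolysed under the conditions of step 5 to 9.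

Step 2.
- What may go wrong: proton exchange between the enolate and not-yet-deprotonated ketone may erode kinetic control, so that triflation also takes place on the internal (C3) side and regioisomers are carried into the carbonylation.
- Fallback: a Shapiro reaction, in which regiochemistry is fixed by the hydrazone geometry and not by enolate equilibria. It sets out from 3 and comes back at 6, bypassing 5.
- Condensation of 3 with 2,4,6-triisopropylbenzenesulfonyl hydrazide (MeOH, rt) gives N'-[(2E,5E)-6,10-dimethylundeca-5,9-dien-2-ylidene]-2,4,6-triisopropylbenzenesulfonohydrazide F3.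
- Two equivalents of n-BuLi (hexane/TMEDA, −78 → 0 °C) remove the N–H and a proton of the methyl group syn to the sulfonamide nitrogen. Loss of sulfinate and N2 gives (5E)-6,10-dimethylundeca-1,5,9-trien-2-yllithium F4.
- F4 is added at −78 °C to an excess of methyl chloroformate to give 6.

Step 5.
- What may go wrong: prolonged exposure to hydroxide may erode the C2 configuration by enolisation of the ester before it is cleaved, and the hydroquinone dianion may be oxidised by traces of air.
- Fallback: replace hydroxide by fluoride through a change of ester. It sets out from 5 and comes back at 9. It carries a different ester through step 4, so it depends on that step tolerating the change.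
- Carbonylation of 5 as in step 3, with 2-(trimethylsilyl)ethanol in place of methanol, gives 2-(trimethylsilyl)ethyl (5E)-6,10-dimethyl-2-methylideneundeca-5,9-dienoate F5.
- Hydroacylation of F5 with 2 as in step 4 gives 2-(trimethylsilyl)ethyl (2S,5E)-2-{2-[5-(tert-butyldimethylsilyloxy)-2-hydroxyphenyl]-2-oxoethyl}-6,10-dimethylundeca-5,9-dienoate F6.
- Bu4NF (3 equiv) in THF under argon, 0 °C → rt, then cleaves the aryl silyl ether and, by attack on silicon with loss of ethene, the ester. Mild acidification gives 9 without any hydroxide.

**Further compounds**
F1 | step 4 | 2,5-bis(methoxymethoxy)benzaldehyde | O=Cc1cc(OCOC)ccc1OCOC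
F2 | step 4 | methyl (2S,5E)-2-{2-[2,5-bis(methoxymethoxy)phenyl]-2-oxoethyl}-6,10-dimethylundeca-5,9-dienoate | CC(C)=CCC/C(C)=C/CC[C@@H](CC(=O)c1cc(OCOC)ccc1OCOC)C(=O)OC
F3 | step 2 | N'-[(2E,5E)-6,10-dimethylundeca-5,9-dien-2-ylidene]-2,4,6-triisopropylbenzenesulfonohydrazide | CC(C)=CCC/C(C)=C/CC/C(C)=N/NS(=O)(=O)c1c(C(C)C)cc(C(C)C)cc1C(C)C
F4 | step 2 | (5E)-6,10-dimethylundeca-1,5,9-trien-2-yllithium | CC(C)=CCC/C(C)=C/CCC(=C)[Li]
F5 | step 5 | 2-(trimethylsilyl)ethyl (5E)-6,10-dimethyl-2-methylideneundeca-5,9-dienoate | CC(C)=CCC/C(C)=C/CCC(=C)C(=O)OCC[Si](C)(C)C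
F6 | step 5 | 2-(trimethylsilyl)ethyl (2S,5E)-2-{2-[5-(tert-butyldimethylsilyloxy)-2-hydroxyphenyl]-2-oxoethyl}-6,10-dimethylundeca-5,9-dienoate | CC(C)=CCC/C(C)=C/CC[C@@H](CC(=O)c1cc(O[Si](C)(C)C(C)(C)C)ccc1O)C(=O)OCC[Si](C)(C)C
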